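**Retrosynthetic overview** (chromene numbering: O1, C2–C4, C4a, C5–C8, C8a)

1. 26 ⇐ 25 (ester hydrolysis) ⇐ 22 (C-acylation at C6 with (R)-2-methylbutanoic acid 23).
2. 22 ⇐ 20: ring B (the carbocycle) is closed last by forming the C4a–C5 bond; an acylketene (C5), released thermally from a dioxinone, C-acylates the preformed 2H-pyran ring A at C4a.
3. Enabling feature: in ring A the unit O1–C8a=C4a is a cyclic dienol ether, so C4a is a nucleophilic β-carbon, while C5–C6–C7 of ring B is a 1,3-dicarbonyl array that can be stored as a dioxinone; C8a–C8–C7–C6–C5 are the five carbons of dioxinone-acetate 9.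
4. 20 ⇐ 18 (Lindlar semihydrogenation, then oxa-6π; ring A) ⇐ acid 13 + enyne 16; quaternary C8 of 13 ⇐ 9 by alkylation with iodide 7, then catalyst-controlled prenylation.
5. 7 (side-chain stereocentre and (E)-enoate) ⇐ Evans deconjugative alkylation of imide 3 with bromide 4; ring order: dioxinone (temporary) → ring A → ring B.

Key step: step 12

Assumption (chemistry): the β-triketone is drawn and made as the C7-enol/C5-keto tautomer given, which exchanges freely with its other enol forms; 4, 23 and the ammonium salt of step 7 are treated as catalogue compounds, and the (S,S) hand of that salt is assigned by analogy with malonate-type substrates (its antipode would be taken if the sense proves opposite).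

**Route**

Step 1  
Reactants: 1 (4S)-4-benzyl-1,3-oxazolidin-2-one; 2 3-methylbut-2-enoyl chloride  
Product: 3 (4S)-4-benzyl-3-(3-methylbut-2-enoyl)-1,3-oxazolidin-2-one  
Conditions: n-BuLi, THF, −78 °C; then 2, −78 → 0 °C  
Reagents that add atoms: none  
Why: N-acylation of the lithiated oxazolidinone by the acid chloride is the standard imide formation; no stereocentre is formed.

Step 2  
Reactants: 3 senecioyl imide; 4 ethyl (2E)-4-bromo-2-methylbut-2-enoate  
Product: 5 ethyl (2E,5S)-6-[(4S)-4-benzyl-2-oxo-1,3-oxazolidin-3-yl]-2-methyl-6-oxo-5-(prop-1-en-2-yl)hex-2-enoate  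
Conditions: NaN(SiMe3)2, THF, −78 °C; then 4, −78 → −45 °C  
Reagents that add atoms: none  
Why: Evans deconjugative alkylation: γ-deprotonation gives the chelated Z(O)-dienolate, which the allylic bromide alkylates at the α-carbon on the face opposite the benzyl group, so the auxiliary sets the (5S) centre (the future side-chain centre) and the (E)-enoate arm arrives intact.

Step 3  
Reactants: 5 alkylated imide  
Product: 6 ethyl (2E,5S)-5-(hydroxymethyl)-2,6-dimethylhepta-2,6-dienoate  
Conditions: NaBH4, THF/H2O (4:1), 0 °C → rt  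
Reagents that add atoms: none  
Why: reductive cleavage of the N-acyloxazolidinone by NaBH4 in wet THF gives the primary alcohol and frees the auxiliary, while the conjugated ethyl ester is a much poorer acceptor and the α-centre should not epimerise under these near-neutral conditions.

Step 4  
Reactants: 6 primary alcohol  
Product: 7 ethyl (2E,5S)-5-(iodomethyl)-2,6-dimethylhepta-2,6-dienoate  
Conditions: PPh3, I2, imidazole, CH2Cl2, 0 °C → rt  
Reagents that add atoms: iodine, II  
Why: Appel-type iodination of the primary alcohol under neutral conditions; the stereocentre is not involved.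

Step 5  
Reactants: 8 2,2,6-trimethyl-4H-1,3-dioxin-4-one  
Product: 9 tert-butyl (2,2-dimethyl-4-oxo-4H-1,3-dioxin-6-yl)acetate  
Conditions: LiN(SiMe3)2 (2.2 equiv), THF, −78 °C; Boc2O, −78 → −30 °C; aq. NH4Cl  
Reagents that add atoms: di-tert-butyl dicarbonate, CC(C)(C)OC(=O)OC(=O)OC(C)(C)C  
Why: Claisen-type C-acylation of the lithium dienolate at its γ-carbon (the second equivalent of base takes up the more acidic product) gives a masked acetonedicarboxylate whose ester carbon, CH2 and dioxinone carbons C6, C5 and C4 are the future C8a, C8, C7, C6 and C5.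

Step 6  
Reactants: 9 dioxinone-acetate; 7 iodide  
Product: 10 8-tert-butyl 1-ethyl (2E,5R,7RS)-7-(2,2-dimethyl-4-oxo-4H-1,3-dioxin-6-yl)-2-methyl-5-(prop-1-en-2-yl)oct-2-enedioate  
Conditions: 9 (2 equiv), NaH (1.5 equiv), DMF, 0 °C; then 7, 0 → 40 °C  
Reagents that add atoms: none  
Why: malonate-type SN2 alkylation of the soft, doubly stabilised sodium enolate at its central carbon by the primary iodide, run with excess 9 so that 10 is not re-deprotonated; the new CH centre is left unselective on purpose because step 7 planarises it again.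

Step 7  
Reactants: 10 monoalkylated dioxinone-acetate; 11 1-bromo-3-methylbut-2-ene  
Product: 12 8-tert-butyl 1-ethyl (2E,5R,7R)-7-(2,2-dimethyl-4-oxo-4H-1,3-dioxin-6-yl)-2-methyl-7-(3-methylbut-2-en-1-yl)-5-(prop-1-en-2-yl)oct-2-enedioate  
Conditions: 11 (3 equiv), (S,S)-N-spiro bis(binaphthyl)ammonium bromide with 3,4,5-trifluorophenyl groups at the 3,3′-positions (5 mol %), CsOH·H2O, toluene, −40 °C  
Reagents that add atoms: none  
Why: Proposed new method: asymmetric phase-transfer prenylation of a vinylogous malonate, in which interfacial deprotonation gives the fully substituted dienolate of 10 as a tight ion pair with the C2-symmetric ammonium cation, which should block one diastereotopic face (the flanks, a bulky tert-butyl ester and a flat dioxinone, are strongly differentiated) so that prenyl bromide adds to the central carbon from the open face and sets the (7R) quaternary centre, the fast low-temperature alkylation outrunning Michael closure onto the enoate; the closest known reaction type is the chiral phase-transfer allylation of α-substituted tert-butyl malonates and β-keto esters to all-carbon quaternary centres, and because C5 is already fixed any minor C7 epimer is a separable diastereomer.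

Step 8  
Reactants: 12 quaternary tert-butyl ester  
Product: 13 (2R,4R,6E)-2-(2,2-dimethyl-4-oxo-4H-1,3-dioxin-6-yl)-8-ethoxy-7-methyl-2-(3-methylbut-2-en-1-yl)-8-oxo-4-(prop-1-en-2-yl)oct-6-enoic acid  
Conditions: Me3SiOTf, 2,6-lutidine, CH2Cl2, 0 °C → rt; aq. citric acid work-up  
Reagents that add atoms: none  
Why: silyl triflate-mediated cleavage of the tert-butyl ester (loss of 2-methylpropene via the silyl ester, hydrolysed on work-up) under lutidine buffering should leave the alkenes, the dioxinone and the ethyl enoate untouched, and the quaternary centre cannot epimerise.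

Step 9  
Reactants: 14 4-methylpent-3-en-2-one  
Product: 16 4-methylpent-3-en-1-yne, via enol phosphate 15 (not isolated)  
Conditions: LiN(iPr)2, THF, −78 °C; ClP(O)(OEt)2, −78 °C → rt; then LiN(iPr)2 (2.3 equiv), −78 °C → rt; distillation  
Reagents that add atoms: none  
Why: kinetic α′-enolisation of the enone, O-phosphorylation and base-induced elimination of the enol phosphate convert the methyl ketone into the terminal alkyne (methyl ketone-to-alkyne conversion via an enol phosphate).

Step 10  
Reactants: 13 acid; 16 enyne  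
Product: 18 ethyl (2E,5R,7R)-7-(2,2-dimethyl-4-oxo-4H-1,3-dioxin-6-yl)-2,12-dimethyl-7-(3-methylbut-2-en-1-yl)-8-oxo-5-(prop-1-en-2-yl)trideca-2,11-dien-9-ynoate, via acid chloride 17 (not isolated)  
Conditions: 1-chloro-N,N,2-trimethylprop-1-en-1-amine, CH2Cl2, 0 °C → rt; then 16, PdCl2(PPh3)2 (2 mol %), CuI (4 mol %), Et3N, THF, rt  
Reagents that add atoms: none  
Why: the acid is converted to its chloride under neutral conditions and coupled with the terminal enyne in an acyl Sonogashira reaction, which tolerates the dioxinone and the esters and gives the cross-conjugated ynone.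

Step 11  
Reactants: 18 ynone  
Product: 20 ethyl (2E,5R,7S)-7-(2,2-dimethyl-4-oxo-4H-1,3-dioxin-6-yl)-7-(2,2-dimethyl-2H-pyran-6-yl)-2,10-dimethyl-5-(prop-1-en-2-yl)undeca-2,9-dienoate, via Z-dienone 19 (not isolated)  
Conditions: H2 (1 atm), Pd/CaCO3 poisoned with Pb(OAc)2 (Lindlar catalyst), quinoline, EtOAc, 0 °C → rt; filtered, then kept at rt in the dark; used without chromatography  
Reagents that add atoms: none  
Why: Lindlar semihydrogenation of the conjugated ynone stops at the (Z)-dienone, whose cis geometry and δ,δ-dimethyl terminus make oxa-6π electrocyclisation to the 2,2-dimethyl-2H-pyran (ring A) spontaneous, fixing the O1–C8a bond before ring B exists; no stereocentre is formed (the 7S descriptor reflects only a change in CIP priorities).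

Step 12  
Reactants: 20 dioxinone–2H-pyran  
Product: 22 ethyl (2E,5R)-5-{[(8R)-7-hydroxy-2,2-dimethyl-8-(3-methylbut-2-en-1-yl)-5-oxo-5,8-dihydro-2H-chromen-8-yl]methyl}-2,6-dimethylhepta-2,6-dienoate, via acylketene 21 (not isolated)  
Conditions: toluene (0.005 M), 110 °C, slow N2 stream  
Reagents that add atoms: none  
Why: Proposed new method: at 110 °C the dioxinone loses acetone by retro-[4+2] to give acylketene 21, whose sp carbon (future C5) is attacked by the pyran carbon that becomes C4a (the β-carbon of the cyclic dienol ether O1–C8a=C4a), and proton transfer within the resulting oxocarbenium/enolate pair restores the dienol ether and delivers the enolised 1,3-dione. The closest known reaction types are the thermal dioxinone-to-acylketene route with intramolecular capture by O- and N-nucleophiles, the intermolecular C–C bond formation of acylketenes with enol ethers and enamines, and ketene-mediated Claisen-type cyclisations of polyketide-like chains. Ring B is the only ring closed here, in a 6-(enolendo)-exo-dig sense at the ketene carbon; ring A is already in place, and any (Z)-dienone valence tautomer is funnelled through it by oxa-6π closure. No stereocentre is created: the C8 quaternary centre has no α-hydrogen and the side-chain centre is remote, so both are carried through unchanged. The step needs C-acylation at C4a rather than reaction at the pyran C3=C4 bond, at the prenyl or isopropenyl alkenes or ketene dimerisation, and this is secured by geometry (only C4a reaches the ketene carbon through a six-membered transition state; attack via C3 would need an eight-membered ring and a [4+2] mode across O1–C8a=C4a a four-membered one), by the high nucleophilicity of the dienol ether and by high dilution. Because O1 is bonded to C8a before the carbocycle exists, the regiochemistry of the chromene is decided by construction and not by a late annulation.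

Step 13  
Reactants: 22 bicyclic enol-dione; 23 (2R)-2-methylbutanoic acid  
Product: 25 ethyl (2E,5R)-5-{[(8R)-7-hydroxy-2,2-dimethyl-6-[(2R)-2-methylbutanoyl]-8-(3-methylbut-2-en-1-yl)-5-oxo-5,8-dihydro-2H-chromen-8-yl]methyl}-2,6-dimethylhepta-2,6-dienoate, via enol ester 24 (not isolated)  
Conditions: 23 (1.2 equiv), DCC, DMAP (1.5 equiv), CH2Cl2, 0 °C → rt  
Reagents that add atoms: none  
Why: carbodiimide esterification of the vinylogous acid followed by DMAP-mediated 1,3 O→C acyl shift (the Fries-type rearrangement used for 2-acylcyclohexane-1,3-diones) places the acyl group on C6, the only carbon between the two oxygenated carbons, and the (2R) centre is brought in intact from 23.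

Step 14  
Reactants: 25 ethyl ester  
Product: 26 (2E,5R)-5-{[(8R)-7-hydroxy-2,2-dimethyl-6-[(2R)-2-methylbutanoyl]-8-(3-methylbut-2-en-1-yl)-5-oxo-5,8-dihydro-2H-chromen-8-yl]methyl}-2,6-dimethylhepta-2,6-dienoic acid (CNP0184919.1)  
Conditions: LiOH·H2O, THF/H2O (3:1), rt; then 1 M HCl to pH 3, 0 °C  
Reagents that add atoms: lithium hydroxide, [Li+].[OH-]  
Why: saponification of the ethyl ester; under base the acidic β-triketone is present as its delocalised enolate, which protects the core and the acyl α-centre, and gentle acidification returns the enol form.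

**Compound list**

1 | (4S)-4-benzyl-1,3-oxazolidin-2-one | O=C1N[C@@H](Cc2ccccc2)CO1 | starting material  
2 | 3-methylbut-2-enoyl chloride | CC(C)=CC(=O)Cl | starting material  
3 | (4S)-4-benzyl-3-(3-methylbut-2-enoyl)-1,3-oxazolidin-2-one | CC(C)=CC(=O)N1[C@@H](Cc2ccccc2)COC1=O | intermediate  
4 | ethyl (2E)-4-bromo-2-methylbut-2-enoate | CCOC(=O)/C(C)=C/CBr | starting material  
5 | ethyl (2E,5S)-6-[(4S)-4-benzyl-2-oxo-1,3-oxazolidin-3-yl]-2-methyl-6-oxo-5-(prop-1-en-2-yl)hex-2-enoate | C=C(C)[C@H](C/C=C(\C)C(=O)OCC)C(=O)N1[C@@H](Cc2ccccc2)COC1=O | intermediate  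
6 | ethyl (2E,5S)-5-(hydroxymethyl)-2,6-dimethylhepta-2,6-dienoate | C=C(C)[C@H](C/C=C(\C)C(=O)OCC)CO | intermediate  
7 | ethyl (2E,5S)-5-(iodomethyl)-2,6-dimethylhepta-2,6-dienoate | C=C(C)[C@H](C/C=C(\C)C(=O)OCC)CI | intermediate  
8 | 2,2,6-trimethyl-4H-1,3-dioxin-4-one | CC1=CC(=O)OC(C)(C)O1 | starting material  
9 | tert-butyl (2,2-dimethyl-4-oxo-4H-1,3-dioxin-6-yl)acetate | CC(C)(C)OC(=O)CC1=CC(=O)OC(C)(C)O1 | intermediate  
10 | 8-tert-butyl 1-ethyl (2E,5R,7RS)-7-(2,2-dimethyl-4-oxo-4H-1,3-dioxin-6-yl)-2-methyl-5-(prop-1-en-2-yl)oct-2-enedioate | C=C(C)[C@H](C/C=C(\C)C(=O)OCC)CC(C(=O)OC(C)(C)C)C1=CC(=O)OC(C)(C)O1 | intermediate  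
11 | 1-bromo-3-methylbut-2-ene | CC(C)=CCBr | starting material  
12 | 8-tert-butyl 1-ethyl (2E,5R,7R)-7-(2,2-dimethyl-4-oxo-4H-1,3-dioxin-6-yl)-2-methyl-7-(3-methylbut-2-en-1-yl)-5-(prop-1-en-2-yl)oct-2-enedioate | C=C(C)[C@H](C/C=C(\C)C(=O)OCC)C[C@@](CC=C(C)C)(C(=O)OC(C)(C)C)C1=CC(=O)OC(C)(C)O1 | intermediate  
13 | (2R,4R,6E)-2-(2,2-dimethyl-4-oxo-4H-1,3-dioxin-6-yl)-8-ethoxy-7-methyl-2-(3-methylbut-2-en-1-yl)-8-oxo-4-(prop-1-en-2-yl)oct-6-enoic acid | C=C(C)[C@H](C/C=C(\C)C(=O)OCC)C[C@@](CC=C(C)C)(C(=O)O)C1=CC(=O)OC(C)(C)O1 | intermediate  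
14 | 4-methylpent-3-en-2-one | CC(=O)C=C(C)C | starting material  
15 | diethyl 4-methylpenta-1,3-dien-2-yl phosphate | C=C(OP(=O)(OCC)OCC)C=C(C)C | intermediate  
16 | 4-methylpent-3-en-1-yne | C#CC=C(C)C | intermediate  
17 | ethyl (2E,5R,7R)-8-chloro-7-(2,2-dimethyl-4-oxo-4H-1,3-dioxin-6-yl)-2-methyl-7-(3-methylbut-2-en-1-yl)-8-oxo-5-(prop-1-en-2-yl)oct-2-enoate | C=C(C)[C@H](C/C=C(\C)C(=O)OCC)C[C@@](CC=C(C)C)(C(=O)Cl)C1=CC(=O)OC(C)(C)O1 | intermediate  
18 | ethyl (2E,5R,7R)-7-(2,2-dimethyl-4-oxo-4H-1,3-dioxin-6-yl)-2,12-dimethyl-7-(3-methylbut-2-en-1-yl)-8-oxo-5-(prop-1-en-2-yl)trideca-2,11-dien-9-ynoate | C=C(C)[C@H](C/C=C(\C)C(=O)OCC)C[C@@](CC=C(C)C)(C(=O)C#CC=C(C)C)C1=CC(=O)OC(C)(C)O1 | intermediate  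
19 | ethyl (2E,5R,7R,9Z)-7-(2,2-dimethyl-4-oxo-4H-1,3-dioxin-6-yl)-2,12-dimethyl-7-(3-methylbut-2-en-1-yl)-8-oxo-5-(prop-1-en-2-yl)trideca-2,9,11-trienoate | C=C(C)[C@H](C/C=C(\C)C(=O)OCC)C[C@@](CC=C(C)C)(C(=O)/C=C\C=C(C)C)C1=CC(=O)OC(C)(C)O1 | intermediate  
20 | ethyl (2E,5R,7S)-7-(2,2-dimethyl-4-oxo-4H-1,3-dioxin-6-yl)-7-(2,2-dimethyl-2H-pyran-6-yl)-2,10-dimethyl-5-(prop-1-en-2-yl)undeca-2,9-dienoate | C=C(C)[C@H](C/C=C(\C)C(=O)OCC)C[C@@](CC=C(C)C)(C1=CC=CC(C)(C)O1)C2=CC(=O)OC(C)(C)O2 | intermediate  
21 | ethyl (2E,5R,7S)-7-(2,2-dimethyl-2H-pyran-6-yl)-2,10-dimethyl-7-(3-oxoprop-2-enoyl)-5-(prop-1-en-2-yl)undeca-2,9-dienoate | C=C(C)[C@H](C/C=C(\C)C(=O)OCC)C[C@@](CC=C(C)C)(C1=CC=CC(C)(C)O1)C(=O)C=C=O | intermediate  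
22 | ethyl (2E,5R)-5-{[(8R)-7-hydroxy-2,2-dimethyl-8-(3-methylbut-2-en-1-yl)-5-oxo-5,8-dihydro-2H-chromen-8-yl]methyl}-2,6-dimethylhepta-2,6-dienoate | C=C(C)[C@H](C/C=C(\C)C(=O)OCC)C[C@]1(CC=C(C)C)C(O)=CC(=O)C2=C1OC(C)(C)C=C2 | intermediate  
23 | (2R)-2-methylbutanoic acid | CC[C@@H](C)C(=O)O | starting material  
24 | ethyl (2E,5R)-5-{[(8R)-2,2-dimethyl-7-{[(2R)-2-methylbutanoyl]oxy}-8-(3-methylbut-2-en-1-yl)-5-oxo-5,8-dihydro-2H-chromen-8-yl]methyl}-2,6-dimethylhepta-2,6-dienoate | C=C(C)[C@H](C/C=C(\C)C(=O)OCC)C[C@]1(CC=C(C)C)C(OC(=O)[C@H](C)CC)=CC(=O)C2=C1OC(C)(C)C=C2 | intermediate  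
25 | ethyl (2E,5R)-5-{[(8R)-7-hydroxy-2,2-dimethyl-6-[(2R)-2-methylbutanoyl]-8-(3-methylbut-2-en-1-yl)-5-oxo-5,8-dihydro-2H-chromen-8-yl]methyl}-2,6-dimethylhepta-2,6-dienoate | C=C(C)[C@H](C/C=C(\C)C(=O)OCC)C[C@]1(CC=C(C)C)C(O)=C(C(=O)[C@H](C)CC)C(=O)C2=C1OC(C)(C)C=C2 | intermediate  
26 | (2E,5R)-5-{[(8R)-7-hydroxy-2,2-dimethyl-6-[(2R)-2-methylbutanoyl]-8-(3-methylbut-2-en-1-yl)-5-oxo-5,8-dihydro-2H-chromen-8-yl]methyl}-2,6-dimethylhepta-2,6-dienoic acid | C=C(C)[C@H](C/C=C(\C)C(=O)O)C[C@]1(CC=C(C)C)C(O)=C(C(=O)[C@H](C)CC)C(=O)C2=C1OC(C)(C)C=C2 | target  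

**Step count and risks**

Total steps: 14. Longest linear sequence: 12 steps (1–4, 6–8, 10–14).

Steps most likely to fail:

1. Step 12 (Proposed new method). What may go wrong: ketene dimerisation or ene-type capture of the acylketene by the prenyl or isopropenyl groups outrunning C-acylation; thermal retro-oxa-6π opening of the pyran, before or after ring closure, with re-closure on the other oxygen, which would erode the regiochemical integrity of ring A. Fallback with known chemistry, setting out from 13 and coming back at 22: through acid chloride 17 as in step 10, iron-catalysed acylation of (4-methylpent-3-en-1-yl)magnesium bromide (Fe(acac)3, THF, −78 °C) would give the homoprenyl ketone F1. Heating F1 with ethanol in toluene (110 °C) would open the dioxinone to the ethyl β-keto ester F2. NaOEt in ethanol would then close ring B by a Dieckmann-type Claisen condensation of the ketone α-carbon onto the ester, making the same C4a–C5 bond and giving the 4a-prenylated trione F3, in which the prenyl group keeps the two carbonyl neighbours of C8 different. DDQ in toluene would finally dehydrogenate that prenyl group and close ring A by oxa-6π onto the C8a oxygen, returning to 22 after chromatographic removal of the isomer closed on the C5 oxygen.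

2. Step 7 (Proposed new method). What may go wrong: poor facial selectivity of the ion-paired dienolate, competing alkylation at oxygen or at the dioxinone α-carbon, or Michael closure of the carbanion onto the enoate. Fallback with known chemistry, setting out from 10 and coming back at 12: plain malonate-type alkylation (K2CO3, acetone, 11, rt) would give 12 together with its C7 epimer F4; because C5 is already fixed the two are diastereomers, and preparative chromatography would supply pure 12, which re-enters at step 8, so stereocontrol is replaced by separation.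

3. Step 6. What may go wrong: E2 elimination of the β-branched homoallylic iodide, re-deprotonation of the product followed by 5-exo Michael closure onto the enoate, or over-alkylation. Fallback setting out from 6 (with 9) and coming back at 10: a Mitsunobu-type dehydrative C-alkylation (PBu3, N,N,N′,N′-tetramethylazodicarboxamide, benzene, rt → 50 °C) would join the alcohol and the acidic C–H compound directly, with no halide and no free carbanion at any time; this fallback makes no compound outside the list (F0).

**Further compounds**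

F1 | step 12 | ethyl (2E,5R,7R)-7-(2,2-dimethyl-4-oxo-4H-1,3-dioxin-6-yl)-2,12-dimethyl-7-(3-methylbut-2-en-1-yl)-8-oxo-5-(prop-1-en-2-yl)trideca-2,11-dienoate | C=C(C)[C@H](C/C=C(\C)C(=O)OCC)C[C@@](CC=C(C)C)(C(=O)CCC=C(C)C)C1=CC(=O)OC(C)(C)O1  
F2 | step 12 | ethyl (2E,5R,7S)-7-(3-ethoxy-3-oxopropanoyl)-2,12-dimethyl-7-(3-methylbut-2-en-1-yl)-8-oxo-5-(prop-1-en-2-yl)trideca-2,11-dienoate | C=C(C)[C@H](C/C=C(\C)C(=O)OCC)C[C@@](CC=C(C)C)(C(=O)CCC=C(C)C)C(=O)CC(=O)OCC  
F3 | step 12 | ethyl (2E,5R)-5-{[(1R,3RS)-1,3-bis(3-methylbut-2-en-1-yl)-2,4,6-trioxocyclohexyl]methyl}-2,6-dimethylhepta-2,6-dienoate | C=C(C)[C@H](C/C=C(\C)C(=O)OCC)C[C@]1(CC=C(C)C)C(=O)CC(=O)C(CC=C(C)C)C1=O  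
F4 | step 7 | 8-tert-butyl 1-ethyl (2E,5R,7S)-7-(2,2-dimethyl-4-oxo-4H-1,3-dioxin-6-yl)-2-methyl-7-(3-methylbut-2-en-1-yl)-5-(prop-1-en-2-yl)oct-2-enedioate | C=C(C)[C@H](C/C=C(\C)C(=O)OCC)C[C@](CC=C(C)C)(C(=O)OC(C)(C)C)C1=CC(=O)OC(C)(C)O1  
F0 | step 6 | none | none  
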